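**Overview**

- Retrosynthesis: the twelve O-methyl groups come off last. Ring C, the only pentaoxygenated ring, is cut across C2–C3, C1–C6 and C3–C4 into an AB aryl ethynyl ether (supplying C2 and C1) and a DE-aryloxy(vinyl)ketene (supplying C3, C6, C5, C4). The A–O–B and D–O–E ethers are cut as Ullmann couplings.
- Enabling feature: in ring C the two adjacent hindered aryl ether carbons C1 (O to ring B) and C6 (O to ring D) lie between the lone C2–H and the three contiguous hydroxyl carbons C3–C5. This pattern maps atom for atom onto an ynol ether (C2–C1) plus an α-aryloxy-β,γ-dioxygenated vinylketene (C3, C6, C5, C4), so both hindered C–O bonds are made beforehand as simple phenol O-alkylations.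
- Forward: rings A, B, D and E are bought as arenes and joined pairwise by copper-catalysed couplings. The AB phenol is turned into the ethynyl ether; the DE phenol is O-alkylated with a chloro keto ester and advanced to an enol ether acid chloride. Ring C forms last in the benzannulation that unites the halves, followed by global demethylation.
- Stereochemistry: the target has no stereocentre. The racemic centre of the keto ester, the enol ether geometry and the transient sp3 centres of the cascade are all erased when ring C aromatises.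

Key step: step 13

Remark: either geometric isomer of the enol ether acid chloride should give the same vinylketene, so isomeric purity is not required; the Z isomer expected from O-methylation of the dissociated enolate is drawn. The six starting materials are taken as commercially available.

**Route**

Step 1
Reactants: 1 4-bromo-2,6-dimethoxyphenol
Product: 2 2-(benzyloxy)-5-bromo-1,3-dimethoxybenzene
Conditions: BnBr, K2CO3, DMF, 23 °C
Reagents that add atoms: benzyl bromide, BrCc1ccccc1
Why: Williamson O-benzylation of the phenoxide masks the ring B hydroxyl so that only the phenol of ring A can enter the copper coupling that follows.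

Step 2
Reactants: 2 2-(benzyloxy)-5-bromo-1,3-dimethoxybenzene; 3 2,4,6-trimethoxyphenol
Product: 4 2-(benzyloxy)-1,3-dimethoxy-5-(2,4,6-trimethoxyphenoxy)benzene
Conditions: CuI (10 mol%), picolinic acid (20 mol%), K3PO4, DMSO, 90 °C, argon
Reagents that add atoms: none
Why: Ullmann diaryl ether coupling with the picolinic acid ligand system, which is suited to di-ortho-substituted phenols, should join the hindered phenol 3 to a bromide that is unhindered at the reacting carbon (flanked by two CH).

Step 3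
Reactants: 4 2-(benzyloxy)-1,3-dimethoxy-5-(2,4,6-trimethoxyphenoxy)benzene
Product: 5 2,6-dimethoxy-4-(2,4,6-trimethoxyphenoxy)phenol
Conditions: H2 (1 atm), Pd/C (palladium on carbon), EtOAc–MeOH, 23 °C
Reagents that add atoms: none
Why: Catalytic hydrogenolysis cleaves only the benzylic C–O bond; the diaryl ether and the methyl ethers are inert.

Step 4
Reactants: 5 2,6-dimethoxy-4-(2,4,6-trimethoxyphenoxy)phenol; 6 trichloroethylene
Product: 8 2-{[(E)-1,2-dichloroethenyl]oxy}-1,3-dimethoxy-5-(2,4,6-trimethoxyphenoxy)benzene, via dichloroacetylene 7 (not isolated)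
Conditions: KH, THF, 0 °C; then Cl2C=CHCl, −50 → 23 °C
Reagents that add atoms: none
Why: Base-mediated dehydrochlorination of trichloroethylene gives dichloroacetylene in the flask, to which the potassium phenoxide adds in anti fashion (nucleophilic vinylation of a phenol), which should give the E dichlorovinyl ether.

Step 5
Reactants: 8 2-{[(E)-1,2-dichloroethenyl]oxy}-1,3-dimethoxy-5-(2,4,6-trimethoxyphenoxy)benzene
Product: 11 2-(ethynyloxy)-1,3-dimethoxy-5-(2,4,6-trimethoxyphenoxy)benzene, via chloroalkynyl ether 9 (not isolated), via lithium aryloxyacetylide 10 (not isolated)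
Conditions: n-BuLi (2.2 equiv), THF, −78 → −40 °C; then MeOH, −78 °C; used promptly
Reagents that add atoms: none
Why: Dehydrochlorination to the chloroalkyne, lithium–chlorine exchange and protonation is the standard dichlorovinyl ether route to ynol ethers; the low temperature should keep ring lithiation from competing, and the two ortho methoxy groups shield the ynol ether.

Step 6
Reactants: 12 3-hydroxy-4,5-dimethoxybenzaldehyde; 13 5-bromo-1,2,3-trimethoxybenzene
Product: 14 3,4-dimethoxy-5-(3,4,5-trimethoxyphenoxy)benzaldehyde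
Conditions: CuI (10 mol%), N,N-dimethylglycine (30 mol%), Cs2CO3, 1,4-dioxane, 100 °C, argon
Reagents that add atoms: none
Why: Amino-acid-promoted Ullmann diaryl ether coupling tolerates the aldehyde and joins a mono-ortho-substituted phenol to a bromide flanked by two CH.

Step 7
Reactants: 14 3,4-dimethoxy-5-(3,4,5-trimethoxyphenoxy)benzaldehyde
Product: 16 3,4-dimethoxy-5-(3,4,5-trimethoxyphenoxy)phenol, via aryl formate 15 (not isolated)
Conditions: mCPBA, CH2Cl2, 0 → 23 °C; aq. NaHCO3 wash; then K2CO3 (0.2 equiv), MeOH, 23 °C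
Reagents that add atoms: mCPBA, OOC(=O)c1cccc(Cl)c1
Why: Dakin-type Baeyer–Villiger oxidation, in which the electron-rich aryl group (para methoxy) migrates in preference to hydrogen to give the formate, followed by base-catalysed methanolysis in the same flask.

Step 8
Reactants: 17 methyl 4-methoxy-3-oxobutanoate
Product: 18 methyl 2-chloro-4-methoxy-3-oxobutanoate (racemic)
Conditions: SO2Cl2 (1.0 equiv), CH2Cl2, 0 → 23 °C
Reagents that add atoms: sulfuryl chloride, ClS(Cl)(=O)=O
Why: Electrophilic α-chlorination of the enol of a β-keto ester is selective for the doubly activated C2, and one equivalent of reagent should stop at the monochloride.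

Step 9
Reactants: 16 3,4-dimethoxy-5-(3,4,5-trimethoxyphenoxy)phenol; 18 methyl 2-chloro-4-methoxy-3-oxobutanoate
Product: 19 methyl 2-[3,4-dimethoxy-5-(3,4,5-trimethoxyphenoxy)phenoxy]-4-methoxy-3-oxobutanoate (racemic)
Conditions: K2CO3, acetone, reflux
Reagents that add atoms: none
Why: Williamson-type SN2 displacement of the activated α-chloride by the phenoxide, as in the standard preparation of 2-aryloxyacetoacetates; this forms the future C6–O bond of ring C without any metal.

Step 10
Reactants: 19 methyl 2-[3,4-dimethoxy-5-(3,4,5-trimethoxyphenoxy)phenoxy]-4-methoxy-3-oxobutanoate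
Product: 20 methyl (2Z)-2-[3,4-dimethoxy-5-(3,4,5-trimethoxyphenoxy)phenoxy]-3,4-dimethoxybut-2-enoate
Conditions: KN(SiMe3)2, THF–DMPU, −78 °C; MeOTf, −78 → 0 °C
Reagents that add atoms: methyl trifluoromethanesulfonate, COS(=O)(=O)C(F)(F)F
Why: O-alkylation of a dissociated potassium β-keto ester enolate by the hard electrophile MeOTf (enol ether formation) should prevail because C-methylation would build a fully substituted carbon next to the aryloxy group; the extended enolate is expected to give the Z isomer.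

Step 11
Reactants: 20 methyl (2Z)-2-[3,4-dimethoxy-5-(3,4,5-trimethoxyphenoxy)phenoxy]-3,4-dimethoxybut-2-enoate
Product: 21 (2Z)-2-[3,4-dimethoxy-5-(3,4,5-trimethoxyphenoxy)phenoxy]-3,4-dimethoxybut-2-enoic acid
Conditions: LiOH, THF–MeOH–H2O, 40 °C; then 1 M HCl to pH 4, 0 °C
Reagents that add atoms: lithium hydroxide, [Li+].[OH-]
Why: Saponification of the methyl ester; the β-methoxy acrylate is a vinylogous carbonate that should survive aqueous base and the brief, cold, mildly acidic work-up.

Step 12
Reactants: 21 (2Z)-2-[3,4-dimethoxy-5-(3,4,5-trimethoxyphenoxy)phenoxy]-3,4-dimethoxybut-2-enoic acid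
Product: 22 (2Z)-2-[3,4-dimethoxy-5-(3,4,5-trimethoxyphenoxy)phenoxy]-3,4-dimethoxybut-2-enoyl chloride
Conditions: 1-chloro-N,N,2-trimethylprop-1-en-1-amine, CH2Cl2, 0 → 23 °C; solvent exchanged for toluene, used at once
Reagents that add atoms: 1-chloro-N,N,2-trimethylprop-1-en-1-amine, CC(C)=C(Cl)N(C)C
Why: Acid chloride formation with an α-chloroenamine releases only a neutral amide and no HCl, so the enol ether and the electron-rich rings should be left untouched.

Step 13
Reactants: 22 (2Z)-2-[3,4-dimethoxy-5-(3,4,5-trimethoxyphenoxy)phenoxy]-3,4-dimethoxybut-2-enoyl chloride; 11 2-(ethynyloxy)-1,3-dimethoxy-5-(2,4,6-trimethoxyphenoxy)benzene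
Product: 27 5-[2,6-dimethoxy-4-(2,4,6-trimethoxyphenoxy)phenoxy]-4-[3,4-dimethoxy-5-(3,4,5-trimethoxyphenoxy)phenoxy]-2,3-dimethoxyphenol, via aryloxy(vinyl)ketene 23 (not isolated), via 4-vinylcyclobutenone 24 (not isolated), via dienylketene 25 (not isolated), via cyclohexa-2,4-dienone 26 (not isolated)
Conditions: Et3N (3 equiv), toluene; 22 added over 4 h to 11 (1.5 equiv) at 23 °C, then 100 °C
Reagents that add atoms: none
Why: Proposed new method: Et3N removes a γ-hydrogen of 22 (the α-carbon bears none) and chloride leaves in a 1,4-dehydrochlorination to give ketene 23, whose carbonyl carbon is attacked by the nucleophilic CH terminus of ynol ether 11 in a (2+2) cycloaddition that forms C2–C3 and C1–C6 and gives cyclobutenone 24; 4π electrocyclic opening then breaks the former acyl–α-carbon bond (C3–C6) to give dienylketene 25, and 6π electrocyclization forms C3–C4 to give dienone 26, which tautomerises to phenol 27. The closest known reaction types are the Danheiser benzannulation of vinylketenes with alkoxy- and siloxyalkynes, the Moore rearrangement of 4-oxy-4-vinylcyclobutenones and the amine-mediated generation of vinylketenes from α,β-unsaturated acid chlorides; an α-aryloxy trioxygenated vinylketene paired with an aryl ethynyl ether is not known. The transient four-membered ring closes by ketene–alkyne (2+2) cycloaddition and ring C closes by disrotatory 6π electrocyclization of the dienylketene. No stereocentre survives, since the sp3 centres of 24 and 26 are racemic and vanish on aromatisation. The step needs regioselectivity in the (2+2) event, secured by the oxygen-polarised ynol ether so that the lone hydrogen ends at C2 between the C1 aryl ether and the C3 hydroxyl, and inward rotation of the vinyl group on opening of 24, secured by the outward preference of the C6 aryloxy donor and by the reversibility of the opening. The oxygen donors on both partners should accelerate the cycloaddition and the ring opening, while slow addition of 22 to an excess of 11 keeps the ketene concentration low against dimerisation and acylation of the product phenol.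

Step 14
Reactants: 27 5-[2,6-dimethoxy-4-(2,4,6-trimethoxyphenoxy)phenoxy]-4-[3,4-dimethoxy-5-(3,4,5-trimethoxyphenoxy)phenoxy]-2,3-dimethoxyphenol
Product: 28 5-[2,6-dihydroxy-4-(2,4,6-trihydroxyphenoxy)phenoxy]-4-[3,4-dihydroxy-5-(3,4,5-trihydroxyphenoxy)phenoxy]benzene-1,2,3-triol (CNP0154768.0)
Conditions: BBr3 (excess), CH2Cl2, −78 → 23 °C; degassed H2O, 0 °C; work-up under argon with degassed solvents
Reagents that add atoms: none
Why: Lewis-acid cleavage of aryl methyl ethers by BBr3 removes all twelve methyl groups by bromide attack at methyl, whereas the diaryl ether bonds offer no carbon open to substitution and should persist.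

**Compound list**

1 | 4-bromo-2,6-dimethoxyphenol | COc1cc(Br)cc(OC)c1O | starting material
2 | 2-(benzyloxy)-5-bromo-1,3-dimethoxybenzene | COc1cc(Br)cc(OC)c1OCc1ccccc1 | intermediate
3 | 2,4,6-trimethoxyphenol | COc1cc(OC)c(O)c(OC)c1 | starting material
4 | 2-(benzyloxy)-1,3-dimethoxy-5-(2,4,6-trimethoxyphenoxy)benzene | COc1cc(OC)c(Oc2cc(OC)c(OCc3ccccc3)c(OC)c2)c(OC)c1 | intermediate
5 | 2,6-dimethoxy-4-(2,4,6-trimethoxyphenoxy)phenol | COc1cc(OC)c(Oc2cc(OC)c(O)c(OC)c2)c(OC)c1 | intermediate
6 | trichloroethylene | ClC=C(Cl)Cl | starting material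
7 | dichloroacetylene | ClC#CCl | intermediate
8 | 2-{[(E)-1,2-dichloroethenyl]oxy}-1,3-dimethoxy-5-(2,4,6-trimethoxyphenoxy)benzene | Cl/C=C(/Cl)Oc1c(OC)cc(Oc2c(OC)cc(OC)cc2OC)cc1OC | intermediate
9 | 2-[(chloroethynyl)oxy]-1,3-dimethoxy-5-(2,4,6-trimethoxyphenoxy)benzene | ClC#COc1c(OC)cc(Oc2c(OC)cc(OC)cc2OC)cc1OC | intermediate
10 | {[2,6-dimethoxy-4-(2,4,6-trimethoxyphenoxy)phenoxy]ethynyl}lithium | [Li]C#COc1c(OC)cc(Oc2c(OC)cc(OC)cc2OC)cc1OC | intermediate
11 | 2-(ethynyloxy)-1,3-dimethoxy-5-(2,4,6-trimethoxyphenoxy)benzene | C#COc1c(OC)cc(Oc2c(OC)cc(OC)cc2OC)cc1OC | intermediate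
12 | 3-hydroxy-4,5-dimethoxybenzaldehyde | COc1cc(C=O)cc(O)c1OC | starting material
13 | 5-bromo-1,2,3-trimethoxybenzene | COc1cc(Br)cc(OC)c1OC | starting material
14 | 3,4-dimethoxy-5-(3,4,5-trimethoxyphenoxy)benzaldehyde | COc1cc(Oc2cc(C=O)cc(OC)c2OC)cc(OC)c1OC | intermediate
15 | 3,4-dimethoxy-5-(3,4,5-trimethoxyphenoxy)phenyl formate | COc1cc(Oc2cc(OC=O)cc(OC)c2OC)cc(OC)c1OC | intermediate
16 | 3,4-dimethoxy-5-(3,4,5-trimethoxyphenoxy)phenol | COc1cc(Oc2cc(O)cc(OC)c2OC)cc(OC)c1OC | intermediate
17 | methyl 4-methoxy-3-oxobutanoate | COCC(=O)CC(=O)OC | starting material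
18 | methyl 2-chloro-4-methoxy-3-oxobutanoate (racemic) | COCC(=O)C(Cl)C(=O)OC | intermediate
19 | methyl 2-[3,4-dimethoxy-5-(3,4,5-trimethoxyphenoxy)phenoxy]-4-methoxy-3-oxobutanoate (racemic) | COCC(=O)C(Oc1cc(OC)c(OC)c(Oc2cc(OC)c(OC)c(OC)c2)c1)C(=O)OC | intermediate
20 | methyl (2Z)-2-[3,4-dimethoxy-5-(3,4,5-trimethoxyphenoxy)phenoxy]-3,4-dimethoxybut-2-enoate | COC/C(OC)=C(/Oc1cc(OC)c(OC)c(Oc2cc(OC)c(OC)c(OC)c2)c1)C(=O)OC | intermediate
21 | (2Z)-2-[3,4-dimethoxy-5-(3,4,5-trimethoxyphenoxy)phenoxy]-3,4-dimethoxybut-2-enoic acid | COC/C(OC)=C(/Oc1cc(OC)c(OC)c(Oc2cc(OC)c(OC)c(OC)c2)c1)C(=O)O | intermediate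
22 | (2Z)-2-[3,4-dimethoxy-5-(3,4,5-trimethoxyphenoxy)phenoxy]-3,4-dimethoxybut-2-enoyl chloride | COC/C(OC)=C(/Oc1cc(OC)c(OC)c(Oc2cc(OC)c(OC)c(OC)c2)c1)C(Cl)=O | intermediate
23 | 2-[3,4-dimethoxy-5-(3,4,5-trimethoxyphenoxy)phenoxy]-3,4-dimethoxybuta-1,3-dien-1-one (enol ether geometry not defined) | COC=C(OC)C(Oc1cc(OC)c(OC)c(Oc2cc(OC)c(OC)c(OC)c2)c1)=C=O | intermediate
24 | 4-(1,2-dimethoxyethenyl)-3-[2,6-dimethoxy-4-(2,4,6-trimethoxyphenoxy)phenoxy]-4-[3,4-dimethoxy-5-(3,4,5-trimethoxyphenoxy)phenoxy]cyclobut-2-en-1-one (racemic) | O=C1C=C(Oc2c(OC)cc(Oc3c(OC)cc(OC)cc3OC)cc2OC)C1(Oc1cc(OC)c(OC)c(Oc2cc(OC)c(OC)c(OC)c2)c1)C(OC)=COC | intermediate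
25 | (3Z)-3-[2,6-dimethoxy-4-(2,4,6-trimethoxyphenoxy)phenoxy]-4-[3,4-dimethoxy-5-(3,4,5-trimethoxyphenoxy)phenoxy]-5,6-dimethoxyhexa-1,3,5-trien-1-one | O=C=C/C(Oc1c(OC)cc(Oc2c(OC)cc(OC)cc2OC)cc1OC)=C(/Oc1cc(OC)c(OC)c(Oc2cc(OC)c(OC)c(OC)c2)c1)C(OC)=COC | intermediate
26 | 3-[2,6-dimethoxy-4-(2,4,6-trimethoxyphenoxy)phenoxy]-4-[3,4-dimethoxy-5-(3,4,5-trimethoxyphenoxy)phenoxy]-5,6-dimethoxycyclohexa-2,4-dien-1-one (racemic) | O=C1C=C(Oc2c(OC)cc(Oc3c(OC)cc(OC)cc3OC)cc2OC)C(Oc2cc(OC)c(OC)c(Oc3cc(OC)c(OC)c(OC)c3)c2)=C(OC)C1OC | intermediate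
27 | 5-[2,6-dimethoxy-4-(2,4,6-trimethoxyphenoxy)phenoxy]-4-[3,4-dimethoxy-5-(3,4,5-trimethoxyphenoxy)phenoxy]-2,3-dimethoxyphenol | COc1cc(OC)c(Oc2cc(OC)c(Oc3cc(O)c(OC)c(OC)c3Oc3cc(OC)c(OC)c(Oc4cc(OC)c(OC)c(OC)c4)c3)c(OC)c2)c(OC)c1 | intermediate
28 | 5-[2,6-dihydroxy-4-(2,4,6-trihydroxyphenoxy)phenoxy]-4-[3,4-dihydroxy-5-(3,4,5-trihydroxyphenoxy)phenoxy]benzene-1,2,3-triol (CNP0154768.0) | Oc1cc(O)c(Oc2cc(O)c(Oc3cc(O)c(O)c(O)c3Oc3cc(O)c(O)c(Oc4cc(O)c(O)c(O)c4)c3)c(O)c2)c(O)c1 | target

**Totals and risks**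

Total step count: 14. Longest linear sequence: 8 steps (steps 6, 7, 9, 10, 11, 12, 13, 14).

Steps most likely to fail:

Step 13 (Proposed new method). The ketene may dimerise or be captured at oxygen before it meets the alkyne, the acid chloride may cyclise onto ring D before dehydrochlorination, or the cyclobutenone may fail to open with the vinyl group turned inward. The fallback uses known chemistry and takes ring C from an arene instead of building it. It sets out from phenol 5 (with 13 and 16 as the other inputs) and returns to the route at 28. Bromide 13 is formylated ortho to bromine (Rieche formylation, Cl2CHOMe, TiCl4, CH2Cl2, 0 °C) to give 6-bromo-2,3,4-trimethoxybenzaldehyde F1. Ullmann coupling of 5 with F1 (CuI, picolinic acid, K3PO4, DMSO, 90 °C), the bromide being activated by the ortho formyl group, should give 6-[2,6-dimethoxy-4-(2,4,6-trimethoxyphenoxy)phenoxy]-2,3,4-trimethoxybenzaldehyde F2. Dakin oxidation (mCPBA, then K2CO3, MeOH) through 6-[2,6-dimethoxy-4-(2,4,6-trimethoxyphenoxy)phenoxy]-2,3,4-trimethoxyphenyl formate F3 gives the hindered 6-[2,6-dimethoxy-4-(2,4,6-trimethoxyphenoxy)phenoxy]-2,3,4-trimethoxyphenol F4. Phenol 16 is converted (Tf2O, pyridine, CH2Cl2) into 3,4-dimethoxy-5-(3,4,5-trimethoxyphenoxy)phenyl trifluoromethanesulfonate F5. Palladium-catalysed C–O coupling of F4 with F5 (Pd(OAc)2, 2-di-tert-butylphosphino-2',4',6'-triisopropylbiphenyl, K3PO4, toluene, 100 °C) should give the trideca-O-methyl pentamer F6, which carries a methoxy group in place of the ring C C3 hydroxyl. F6 is demethylated with BBr3 as in step 14 to reach 28.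

Step 5. The terminal aryloxyacetylene may hydrate or oligomerise during work-up and concentration, and ring lithiation may compete with the elimination. The fallback sets out from dichlorovinyl ether 8 and returns to the route at 11. The lithium acetylide 10, generated as in step 5, is quenched with Me3SiCl instead of methanol to give {[2,6-dimethoxy-4-(2,4,6-trimethoxyphenoxy)phenoxy]ethynyl}trimethylsilane F7, a C-silylated ynol ether expected to tolerate chromatography and storage. It is desilylated (K2CO3, MeOH–THF, 0 °C) immediately before step 13, and the solution of 11 is passed on without concentration.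

Step 14. Cleavage of the twelve ethers may stop short at the most hindered positions, and the pyrogallol and phloroglucinol units may oxidise in air during purification of the very polar product. The fallback sets out from 27 and returns to the route at 28. The crude product of the BBr3 treatment is not purified but exhaustively acetylated (Ac2O, pyridine, DMAP, 23 °C) to the tridecaacetate F8 of 28, an air-stable, non-polar compound from which under-demethylated congeners should separate on silica. Acid-catalysed methanolysis (HCl generated from AcCl in degassed MeOH, 23 °C, argon) then releases 28 with only volatile by-products.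

**Further compounds**

F1 | step 13 | 6-bromo-2,3,4-trimethoxybenzaldehyde | COc1cc(Br)c(C=O)c(OC)c1OC
F2 | step 13 | 6-[2,6-dimethoxy-4-(2,4,6-trimethoxyphenoxy)phenoxy]-2,3,4-trimethoxybenzaldehyde | COc1cc(Oc2c(OC)cc(Oc3c(OC)cc(OC)cc3OC)cc2OC)c(C=O)c(OC)c1OC
F3 | step 13 | 6-[2,6-dimethoxy-4-(2,4,6-trimethoxyphenoxy)phenoxy]-2,3,4-trimethoxyphenyl formate | COc1cc(Oc2c(OC)cc(Oc3c(OC)cc(OC)cc3OC)cc2OC)c(OC=O)c(OC)c1OC
F4 | step 13 | 6-[2,6-dimethoxy-4-(2,4,6-trimethoxyphenoxy)phenoxy]-2,3,4-trimethoxyphenol | COc1cc(Oc2c(OC)cc(Oc3c(OC)cc(OC)cc3OC)cc2OC)c(O)c(OC)c1OC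
F5 | step 13 | 3,4-dimethoxy-5-(3,4,5-trimethoxyphenoxy)phenyl trifluoromethanesulfonate | COc1cc(Oc2cc(OS(=O)(=O)C(F)(F)F)cc(OC)c2OC)cc(OC)c1OC
F6 | step 13 | 1-[2,6-dimethoxy-4-(2,4,6-trimethoxyphenoxy)phenoxy]-2-[3,4-dimethoxy-5-(3,4,5-trimethoxyphenoxy)phenoxy]-3,4,5-trimethoxybenzene | COc1cc(OC)c(Oc2cc(OC)c(Oc3cc(OC)c(OC)c(OC)c3Oc3cc(OC)c(OC)c(Oc4cc(OC)c(OC)c(OC)c4)c3)c(OC)c2)c(OC)c1
F7 | step 5 | {[2,6-dimethoxy-4-(2,4,6-trimethoxyphenoxy)phenoxy]ethynyl}trimethylsilane | C[Si](C)(C)C#COc1c(OC)cc(Oc2c(OC)cc(OC)cc2OC)cc1OC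
F8 | step 14 | tridecaacetate of 28 | CC(=O)Oc1cc(OC(C)=O)c(Oc2cc(OC(C)=O)c(Oc3cc(OC(C)=O)c(OC(C)=O)c(OC(C)=O)c3Oc3cc(OC(C)=O)c(OC(C)=O)c(Oc4cc(OC(C)=O)c(OC(C)=O)c(OC(C)=O)c4)c3)c(OC(C)=O)c2)c(OC(C)=O)c1
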